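## Analysis of the target

Target 20 joins two 5,7-dihydroxy-2,2-dimethylchroman units (ring systems A and B, each a fully substituted benzene ring fused to a dimethylpyran ring) through one sp3 carbon, C1′, which also carries H and a 5-methylhexyl chain (C2′–C7′). Ring system A bears an (R)-2-methylbutanoyl group at C8A and ring system B an isobutyryl group at C8B, and in each ring the pyran oxygen O1 is ortho to the acyl group (8-acyl, not 6-acyl chroman). CIP analysis of the SMILES gives (R) at the α-carbon of the 2-methylbutanoyl group and (R) at C1′; the two centres are remote and independent, and the α-carbon, taken from the chiral pool, is epimerisable next to the ketone. The two aryl groups on C1′ are constitutionally identical except for one extra carbon at the end of the acyl side chain, seven bonds from C1′, so no reagent or catalyst can be expected to tell them apart, and the α-centre, five bonds away, cannot bias the methine. A bis(ortho-hydroxyaryl)methine can fragment through retro-Friedel–Crafts (ortho-quinone methide) pathways in acid or base, which would scramble C1′, so the last steps must be neutral. The feature the route uses is that C1′ sits on C6A, ortho to the phenolic oxygen O5A, and continues as C2′–C3′. The array O5A–C5A=C6A–C1′–C2′=C3′ is the product pattern of an aromatic Claisen rearrangement of an O5A allyl ether, and the C2′=C3′ alkene is only two hydrogens away from the saturated chain of the target. The difficulty is therefore concentrated in one question: how to make the two near-identical aryl groups different at the moment C1′ is set.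

## Retrosynthetic reasoning

**20 ⇒ 19.** The two phenols of ring B are masked as benzyl ethers. They are released last by hydrogenolysis, which needs neither acid nor base and so cannot trigger aryl exchange at C1′.

**19 ⇒ 18.** A C2′=C3′ (E)-alkene is introduced retrosynthetically. Forward, it must be saturated without migration into the allylic, doubly benzylic C1′ position, so a metal-free hydrogen transfer is planned.

**18 ⇒ 16 (key disconnection).** The C6A–C1′ bond is cut and O5A is reconnected to C3′, giving allyl aryl ether 16. Forward, this is a [3,3]-sigmatropic shift that forms the ring A–methine bond and sets C1′ by chirality transfer from C3′. The cut makes the two rings constitutionally different in the precursor, ring A being bound through oxygen and ring B through carbon, so the impossible aryl/aryl discrimination becomes the configuration of an ordinary secondary carbinol carbon plus an (E)-alkene. The other ortho position (C4aA) and the para position (C8A) of O5A are blocked, so only C6A can accept the allyl unit.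

**16 ⇒ 15 + 12.** The O5A–C3′ bond is made by Mitsunobu etherification with inversion. In 15 only the C5–OH is free of hydrogen bonding and acidic (para to the acyl group); the C7–OH is chelated to the ketone. Ring B in 12 must be fully O-protected so that it offers no competing phenol. The ring with the epimerisable (R)-acyl group is chosen as the ether partner because it then sees the fewest steps. With this assignment an (R)-ether 16, hence an (S)-alcohol 12, is required.

**12 ⇒ 11 ⇒ 7 + 10.** The carbinol centre comes from an oxazaborolidine-catalysed reduction of enone 11. The aryl–alkene bond of 11 comes from a Heck reaction of aryl iodide 7 with vinyl ketone 10, which fixes the (E)-geometry.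

**7 ⇒ 6 ⇒ 5.** Iodination of 5 can only occur at C6, the last free ring position. Benzylation follows so that C6 cannot be C-alkylated.

**5 and 15 ⇒ 3 + 4, and 3 + 13 (via 14).** Both acyl groups are introduced by Friedel–Crafts acylation of the common chroman 3. C8 (ortho to one hydroxyl and para to the other) is expected to react in preference to C6 (between two hydroxyls).

**3 ⇒ 1 + 2.** The chroman ring is annulated onto C3-symmetric 1, where the first C-alkylation has no regiochemical choice.

**10 ⇒ 8 + 9.** The vinyl ketone is made in one step by acylation of a vinyl-metal reagent.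

## Alternatives that were turned down

**Alternative 1:** (textbook) Both aryl–C1′ bonds are cut. Forward, 5 and 15 are condensed with 6-methylheptanal (A1) through ortho-quinone methide A2 in a double Friedel–Crafts alkylation. A one-pot version gives a statistical mixture of hetero- and homo-dimers such as A3. A stepwise version fixes constitution but not configuration: the rings differ by one remote carbon and the α-centre is five bonds from C1′, so both C1′ epimers should form equally and would be very hard to separate. A chiral Brønsted acid variant would have to control the face of a mobile, alkyl-substituted quinone methide that can tautomerise to a styrene, under conditions where the product can revert. It is the shortest route (about five steps) but leaves the one real problem unsolved, and it is kept only as the fallback for the key step.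

**Alternative 2:** The two aryl–acyl bonds are cut to give the prochiral, symmetric bis(chromanyl)alkane A4 (from 3 and A1). Forward, a catalyst-controlled acylation of one of the two enantiotopic rings of A4 is followed by acylation of the other ring with 14. Formation of A4 faces a C6/C8 choice on each ring. A4 has four phenols, and acyl transfer between the close-lying phenols of the two rings would convert one enantiomer into the other. The O-to-C acyl shift needs Lewis acid, under which such diarylmethines exchange aryl groups. Precedent for remote desymmetrisation exists only for much simpler bisphenols.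

**Alternative 3:** The C1′–H bond is cut to give the 1,1-diarylalkene A5. Forward, A5 is reduced by enantioselective hydrogenation. A5 exists as E and Z isomers that differ only in which near-identical aryl group is cis to the chain; they would form in equal amounts, be inseparable, and give opposite configurations at C1′ with the same catalyst. The tetra-ortho-substituted rings stand orthogonal to the alkene and shield it. Building A5 requires the diaryl ketone A6 and an olefination at its very hindered carbonyl.

Key step: step 10

Assumption: (R)-2-methylbutanoic acid (13) is purchased in high enantiomeric purity.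

## Route

Step 1
Reactants: 1 phloroglucinol, 2 isoprene
Product: 3 2,2-dimethylchroman-5,7-diol
Conditions: Amberlyst 15 (cat.), THF–heptane, 65 °C; isoprene added slowly, phloroglucinol kept in excess
Reagents that add atoms: none
Why: Acid-catalysed Friedel–Crafts prenylation followed by Markovnikov hydroalkoxylation of the prenyl alkene by the neighbouring phenol closes the six-membered ether in a 1:1 addition that sets nothing free. The threefold symmetry of phloroglucinol removes any regiochemical choice, and keeping it in excess over isoprene suppresses a second annulation; the unchanged excess is washed out with water.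

Step 2
Reactants: 3 2,2-dimethylchroman-5,7-diol, 4 isobutyryl chloride
Product: 5 1-(5,7-dihydroxy-2,2-dimethylchroman-8-yl)-2-methylpropan-1-one
Conditions: AlCl3 (3.5 equiv), CH2Cl2–PhNO2, 0 °C to rt
Reagents that add atoms: none
Why: Friedel–Crafts acylation; C8 (ortho to one hydroxyl, para to the other) is expected to react in preference to C6, which lies between two aluminium-bound phenoxides, as is usual for resorcinol-type arenes; any C6 isomer should be separable by chromatography.

Step 3
Reactants: 5 1-(5,7-dihydroxy-2,2-dimethylchroman-8-yl)-2-methylpropan-1-one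
Product: 6 1-(5,7-dihydroxy-6-iodo-2,2-dimethylchroman-8-yl)-2-methylpropan-1-one
Conditions: N-iodosuccinimide (1.05 equiv), MeCN, 0 °C to rt, dark
Reagents that add atoms: N-iodosuccinimide, O=C1CCC(=O)N1I
Why: Electrophilic aromatic iodination at the only remaining ring C–H (C6), which is activated by three oxygens; iodine is placed before benzylation so that C6 cannot be C-benzylated.

Step 4
Reactants: 6 1-(5,7-dihydroxy-6-iodo-2,2-dimethylchroman-8-yl)-2-methylpropan-1-one
Product: 7 1-[5,7-bis(benzyloxy)-6-iodo-2,2-dimethylchroman-8-yl]-2-methylpropan-1-one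
Conditions: benzyl bromide (2.5 equiv), K2CO3, DMF, 60 °C
Reagents that add atoms: benzyl bromide, BrCc1ccccc1
Why: Williamson etherification of both phenols (the chelated C7–OH needs warm DMF); the polar aprotic medium favours O-alkylation over dearomatising C-alkylation, and benzyl is chosen because it leaves under neutral hydrogenolysis.

Step 5
Reactants: 8 4-methylpentanoyl chloride, 9 tributyl(vinyl)stannane
Product: 10 6-methylhept-1-en-3-one
Conditions: PdCl2(PPh3)2 (2 mol%), BHT (trace), THF, 60 °C
Reagents that add atoms: none
Why: Stille acylation of an acid chloride with a vinylstannane gives the vinyl ketone in one step; it should be used promptly to avoid polymerisation.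

Step 6
Reactants: 7 1-[5,7-bis(benzyloxy)-6-iodo-2,2-dimethylchroman-8-yl]-2-methylpropan-1-one, 10 6-methylhept-1-en-3-one
Product: 11 (E)-1-[5,7-bis(benzyloxy)-8-isobutyryl-2,2-dimethylchroman-6-yl]-6-methylhept-1-en-3-one
Conditions: Pd(OAc)2 (10 mol%), Bu4NCl, NaHCO3, DMF, 85 °C
Reagents that add atoms: none
Why: Mizoroki–Heck reaction under ligand-free phase-transfer conditions; syn insertion at the unsubstituted alkene terminus and syn β-hydride elimination should give the (E)-enone, and the iodide offsets the di-ortho substitution.

Step 7
Reactants: 11 (E)-1-[5,7-bis(benzyloxy)-8-isobutyryl-2,2-dimethylchroman-6-yl]-6-methylhept-1-en-3-one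
Product: 12 (S,E)-1-[5,7-bis(benzyloxy)-6-(3-hydroxy-6-methylhept-1-en-1-yl)-2,2-dimethylchroman-8-yl]-2-methylpropan-1-one
Conditions: (R)-2-methyl-CBS-oxazaborolidine (20 mol%), catecholborane (1.8 equiv), PhMe, −78 °C; MeOH, then aq. NaOH work-up
Reagents that add atoms: none
Why: Corey–Bakshi–Shibata reduction; the enone carbonyl binds with the alkenyl group as the large substituent, so the (R)-catalyst should deliver hydride to give the (S)-allylic alcohol (mirror image of the (S)-catalyst/acetophenone case), while the twisted, di-ortho-substituted isobutyryl ketone is too hindered to compete.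

Step 8
Reactants: 13 (R)-2-methylbutanoic acid, 3 2,2-dimethylchroman-5,7-diol
Product: 15 (R)-1-(5,7-dihydroxy-2,2-dimethylchroman-8-yl)-2-methylbutan-1-one, via (R)-2-methylbutanoyl chloride 14 (not isolated)
Conditions: (COCl)2, DMF (cat.), CH2Cl2, 0 °C to rt; then 3, AlCl3 (3.5 equiv), CH2Cl2–PhNO2, 0 °C to rt
Reagents that add atoms: oxalyl chloride, ClC(=O)C(Cl)=O (its chlorine is carried only by intermediate 14)
Why: Base-free acid chloride formation avoids the ketene pathway, and Friedel–Crafts acylation at C8 follows the regiochemistry of step 2; keeping the temperature at or below room temperature limits enolisation of the aluminium-bound ketone, so the (R)-α-centre should be retained.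

Step 9
Reactants: 15 (R)-1-(5,7-dihydroxy-2,2-dimethylchroman-8-yl)-2-methylbutan-1-one, 12 (S,E)-1-[5,7-bis(benzyloxy)-6-(3-hydroxy-6-methylhept-1-en-1-yl)-2,2-dimethylchroman-8-yl]-2-methylpropan-1-one
Product: 16 (R)-1-[5-({(R,E)-1-[5,7-bis(benzyloxy)-8-isobutyryl-2,2-dimethylchroman-6-yl]-6-methylhept-1-en-3-yl}oxy)-7-hydroxy-2,2-dimethylchroman-8-yl]-2-methylbutan-1-one
Conditions: PPh3, DIAD, PhMe, 0 °C
Reagents that add atoms: none
Why: Mitsunobu etherification with SN2 inversion at C3′ (S to R); only the non-chelated, more acidic C5–OH of 15 reacts, the C7–OH being held in a hydrogen bond to the ketone. Toluene and low temperature disfavour ionisation, and the di-ortho-substituted ring B is twisted out of conjugation, which weakens allyl cation stabilisation and blocks SN2′ attack at C1′.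

Step 10
Reactants: 16 (R)-1-[5-({(R,E)-1-[5,7-bis(benzyloxy)-8-isobutyryl-2,2-dimethylchroman-6-yl]-6-methylhept-1-en-3-yl}oxy)-7-hydroxy-2,2-dimethylchroman-8-yl]-2-methylbutan-1-one
Product: 18 (R)-1-(6-{(S,E)-1-[5,7-bis(benzyloxy)-8-isobutyryl-2,2-dimethylchroman-6-yl]-6-methylhept-2-en-1-yl}-5,7-dihydroxy-2,2-dimethylchroman-8-yl)-2-methylbutan-1-one, via ring-A ortho-dienone tautomer 17 (not isolated)
Conditions: degassed o-xylene (0.02 M), 135 °C, sealed tube
Reagents that add atoms: none
Why: Thermal aromatic Claisen rearrangement: a concerted, suprafacial [3,3]-sigmatropic shift in which O5A–C3′ breaks as C6A–C1′ forms, giving ortho-dienone 17, which tautomerises irreversibly to phenol 18. The closest known reaction type is the Claisen rearrangement of enantioenriched secondary (E)-γ-substituted allyl aryl ethers, cinnamyl-type ethers included, which proceeds with 1,3-chirality transfer. No ring is closed; the only cyclic array is the six-membered chair transition state. The new centre C1′ is controlled by three substrate elements: the (R)-configuration at C3′, the (E)-alkene, and the preference of the 3-methylbutyl group for the pseudo-equatorial position (A(1,3) strain otherwise); together they put C6A on one face of C1′ and give the new C2′=C3′ alkene as E. Because ring A arrives through oxygen while ring B already sits on carbon, the two near-identical aryl groups are distinguished by constitution and not by a reagent. Regioselectivity is secured by the substrate: the other ortho position (C4aA) and the para position (C8A) of O5A are substituted, so only C6A can rearomatise. The selectivity that has to be won is the concerted shift over C–O heterolysis, which would scramble C3′ and give formal [1,3] products; an acid-free non-polar medium and the twist of ring B out of conjugation with the allyl unit both disfavour ionisation.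

Step 11
Reactants: 18 (R)-1-(6-{(S,E)-1-[5,7-bis(benzyloxy)-8-isobutyryl-2,2-dimethylchroman-6-yl]-6-methylhept-2-en-1-yl}-5,7-dihydroxy-2,2-dimethylchroman-8-yl)-2-methylbutan-1-one
Product: 19 (R)-1-(6-{(S)-1-[5,7-bis(benzyloxy)-8-isobutyryl-2,2-dimethylchroman-6-yl]-6-methylheptyl}-5,7-dihydroxy-2,2-dimethylchroman-8-yl)-2-methylbutan-1-one
Conditions: 2-nitrobenzenesulfonylhydrazide (excess), Et3N, CH2Cl2, rt
Reagents that add atoms: none
Why: Diimide reduction transfers two hydrogens concertedly and syn to the trans-disubstituted alkene without any metal hydride, so the allylic, doubly benzylic C1′ cannot be scrambled by double-bond migration; aryl ketones and benzyl ethers are inert.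

Step 12
Reactants: 19 (R)-1-(6-{(S)-1-[5,7-bis(benzyloxy)-8-isobutyryl-2,2-dimethylchroman-6-yl]-6-methylheptyl}-5,7-dihydroxy-2,2-dimethylchroman-8-yl)-2-methylbutan-1-one
Product: 20 (R)-1-(6-{(R)-1-[5,7-dihydroxy-8-isobutyryl-2,2-dimethylchroman-6-yl]-6-methylheptyl}-5,7-dihydroxy-2,2-dimethylchroman-8-yl)-2-methylbutan-1-one (CNP0287681.1)
Conditions: H2 (1 atm), 10% Pd/C, EtOAc, rt
Reagents that add atoms: none
Why: Neutral hydrogenolysis of the two aryl benzyl ethers avoids the acid or base that could fragment the bis(ortho-hydroxyaryl)methine or epimerise the α-keto centre; the chelated aryl ketones should survive balloon pressure. The C1′ descriptor changes from S to R only because the CIP ranking of the two aryl groups inverts on debenzylation; the spatial arrangement is unchanged.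

## Compound list

1 | phloroglucinol (benzene-1,3,5-triol) | Oc1cc(O)cc(O)c1 | starting material
2 | isoprene (2-methylbuta-1,3-diene) | C=CC(C)=C | starting material
3 | 2,2-dimethylchroman-5,7-diol | CC1(C)CCc2c(O)cc(O)cc2O1 | intermediate
4 | isobutyryl chloride | CC(C)C(Cl)=O | starting material
5 | 1-(5,7-dihydroxy-2,2-dimethylchroman-8-yl)-2-methylpropan-1-one | CC(C)C(=O)c1c(O)cc(O)c2c1OC(C)(C)CC2 | intermediate
6 | 1-(5,7-dihydroxy-6-iodo-2,2-dimethylchroman-8-yl)-2-methylpropan-1-one | CC(C)C(=O)c1c(O)c(I)c(O)c2c1OC(C)(C)CC2 | intermediate
7 | 1-[5,7-bis(benzyloxy)-6-iodo-2,2-dimethylchroman-8-yl]-2-methylpropan-1-one | CC(C)C(=O)c1c(OCc3ccccc3)c(I)c(OCc3ccccc3)c2c1OC(C)(C)CC2 | intermediate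
8 | 4-methylpentanoyl chloride | CC(C)CCC(Cl)=O | starting material
9 | tributyl(vinyl)stannane | CCCC[Sn](CCCC)(CCCC)C=C | starting material
10 | 6-methylhept-1-en-3-one | CC(C)CCC(=O)C=C | intermediate
11 | (E)-1-[5,7-bis(benzyloxy)-8-isobutyryl-2,2-dimethylchroman-6-yl]-6-methylhept-1-en-3-one | CC(C)C(=O)c1c(OCc3ccccc3)c(/C=C/C(=O)CCC(C)C)c(OCc3ccccc3)c2c1OC(C)(C)CC2 | intermediate
12 | (S,E)-1-[5,7-bis(benzyloxy)-6-(3-hydroxy-6-methylhept-1-en-1-yl)-2,2-dimethylchroman-8-yl]-2-methylpropan-1-one | CC(C)C(=O)c1c(OCc3ccccc3)c(/C=C/[C@@H](O)CCC(C)C)c(OCc3ccccc3)c2c1OC(C)(C)CC2 | intermediate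
13 | (R)-2-methylbutanoic acid | CC[C@@H](C)C(=O)O | starting material
14 | (R)-2-methylbutanoyl chloride | CC[C@@H](C)C(Cl)=O | intermediate
15 | (R)-1-(5,7-dihydroxy-2,2-dimethylchroman-8-yl)-2-methylbutan-1-one | CC[C@@H](C)C(=O)c1c(O)cc(O)c2c1OC(C)(C)CC2 | intermediate
16 | (R)-1-[5-({(R,E)-1-[5,7-bis(benzyloxy)-8-isobutyryl-2,2-dimethylchroman-6-yl]-6-methylhept-1-en-3-yl}oxy)-7-hydroxy-2,2-dimethylchroman-8-yl]-2-methylbutan-1-one | CC[C@@H](C)C(=O)c1c(O)cc(O[C@H](CCC(C)C)/C=C/c3c(OCc5ccccc5)c(C(=O)C(C)C)c4OC(C)(C)CCc4c3OCc6ccccc6)c2c1OC(C)(C)CC2 | intermediate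
17 | ring-A cyclohexa-2,4-dienone tautomer of 18 (C5A=O; C6A sp3, bearing H and the C1′ substituent; C1′ configured as in 18, C6A configuration transient) | CC[C@@H](C)C(=O)C1=C(O)C([C@H](/C=C/CCC(C)C)c3c(OCc5ccccc5)c(C(=O)C(C)C)c4OC(C)(C)CCc4c3OCc6ccccc6)C(=O)C2=C1OC(C)(C)CC2 | intermediate
18 | (R)-1-(6-{(S,E)-1-[5,7-bis(benzyloxy)-8-isobutyryl-2,2-dimethylchroman-6-yl]-6-methylhept-2-en-1-yl}-5,7-dihydroxy-2,2-dimethylchroman-8-yl)-2-methylbutan-1-one | CC[C@@H](C)C(=O)c1c(O)c([C@H](/C=C/CCC(C)C)c3c(OCc5ccccc5)c(C(=O)C(C)C)c4OC(C)(C)CCc4c3OCc6ccccc6)c(O)c2c1OC(C)(C)CC2 | intermediate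
19 | (R)-1-(6-{(S)-1-[5,7-bis(benzyloxy)-8-isobutyryl-2,2-dimethylchroman-6-yl]-6-methylheptyl}-5,7-dihydroxy-2,2-dimethylchroman-8-yl)-2-methylbutan-1-one | CC[C@@H](C)C(=O)c1c(O)c([C@H](CCCCC(C)C)c3c(OCc5ccccc5)c(C(=O)C(C)C)c4OC(C)(C)CCc4c3OCc6ccccc6)c(O)c2c1OC(C)(C)CC2 | intermediate
20 | (R)-1-(6-{(R)-1-[5,7-dihydroxy-8-isobutyryl-2,2-dimethylchroman-6-yl]-6-methylheptyl}-5,7-dihydroxy-2,2-dimethylchroman-8-yl)-2-methylbutan-1-one (CNP0287681.1) | CC[C@@H](C)C(=O)c1c(O)c([C@H](CCCCC(C)C)c2c(O)c3c(c(C(=O)C(C)C)c2O)OC(C)(C)CC3)c(O)c2c1OC(C)(C)CC2 | target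

## Step count and least certain steps

Total step count: 12. Longest linear sequence: 10 steps (1 → 3 → 5 → 6 → 7 → 11 → 12 → 16 → 18 → 19 → 20; steps 1, 2, 3, 4, 6, 7, 9, 10, 11, 12).

**Step 10 (key step).** The most likely failure is heterolysis of the allylic C–O bond competing with the concerted shift. The leaving group is an acyl-stabilised phenoxide and the allyl unit carries an electron-rich aryl group, so ion-pair recombination could erode chirality transfer and give formal [1,3] migration. A second risk is steric retardation at the crowded C6A/C1′ junction, forcing temperatures at which the chain alkene migrates or the α-keto centre epimerises.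
Fallback: the route is left at 5 and 15 and rejoined at 20. A Betti-type three-component condensation of 5 with commercial 6-methylheptanal and pyrrolidine would give the racemic Mannich base 1-{5,7-dihydroxy-2,2-dimethyl-6-[6-methyl-1-(pyrrolidin-1-yl)heptyl]chroman-8-yl}-2-methylpropan-1-one F1. Treating F1 with 15 and a BINOL-derived chiral phosphoric acid (3,3′-bis(2,4,6-triisopropylphenyl) type) in toluene would eliminate pyrrolidine to the ring B ortho-quinone methide and add C6 of 15 in a catalyst-controlled Friedel–Crafts step, giving 20 directly. The catalyst enantiomer that favours the (R)-methine would have to be found by screening.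

**Step 9.** The most likely failure is ionisation of the activated allylic alcohol before displacement, with loss of inversion fidelity or attack at the wrong allyl terminus; some C-alkylation of the phloroglucinol ring is also possible.
Fallback: the route is left at 11 and rejoined at 16. Reduction of 11 with the (S)-oxazaborolidine and catecholborane would give (R,E)-1-[5,7-bis(benzyloxy)-6-(3-hydroxy-6-methylhept-1-en-1-yl)-2,2-dimethylchroman-8-yl]-2-methylpropan-1-one F2. Methyl chloroformate and pyridine would convert it into the (R,E)-allylic methyl carbonate F3. A Tsuji–Trost etherification of F3 with 15 (Pd2(dba)3, PPh3, THF, rt) should go through a π-allyl complex of divalent palladium with double inversion (net retention), and attack at the alkyl-bearing terminus remote from the hindered aryl group would give 16.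

**Step 2.** The most likely failure is acylation at C6 instead of C8, or Lewis-acid opening of the tertiary chroman ether.
Fallback: the route is left at 1 and 4 and rejoined at 5. Acylation of 1 with 4 (AlCl3) would give 2-methyl-1-(2,4,6-trihydroxyphenyl)propan-1-one F4. Benzylation of the most acidic para hydroxyl (benzyl bromide, 1 equiv, K2CO3, acetone) would give 1-[4-(benzyloxy)-2,6-dihydroxyphenyl]-2-methylpropan-1-one F5. Condensation with 3-methylbut-2-enal (ethylenediammonium diacetate, xylene, reflux) proceeds by Knoevenagel condensation and oxa-6π electrocyclisation; with the para oxygen blocked, the pyran oxygen must be ortho to the acyl group, giving 1-[5-(benzyloxy)-7-hydroxy-2,2-dimethyl-2H-chromen-8-yl]-2-methylpropan-1-one F6. H2 over Pd/C would saturate the chromene and remove the benzyl group to give 5.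

**Step 8.** The same loss of regiocontrol as in step 2 applies, with the added risk of partial enolisation of the aluminium-bound ketone and erosion of the (R)-α-centre.
Fallback: the route is left at 1 and 14 and rejoined at 15. Acylation of the more nucleophilic 1 with 14 at lower temperature (AlCl3, −10 °C) would give (R)-2-methyl-1-(2,4,6-trihydroxyphenyl)butan-1-one F7. Para-O-benzylation would give (R)-1-[4-(benzyloxy)-2,6-dihydroxyphenyl]-2-methylbutan-1-one F8. Condensation with 3-methylbut-2-enal and ethylenediammonium diacetate would give (R)-1-[5-(benzyloxy)-7-hydroxy-2,2-dimethyl-2H-chromen-8-yl]-2-methylbutan-1-one F9. H2 over Pd/C would give 15; all operations after the acylation are neutral.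

**Step 6.** The most likely failure is slow oxidative addition and insertion at the di-ortho-substituted iodide, with competing hydrodeiodination and polymerisation of the vinyl ketone.
Fallback: the route is left at 5 and rejoined at 11. Vilsmeier–Haack formylation of 5 (POCl3, DMF) at its only free position would give 5,7-dihydroxy-8-isobutyryl-2,2-dimethylchroman-6-carbaldehyde F10. Benzylation (benzyl bromide, K2CO3, DMF) would give 5,7-bis(benzyloxy)-8-isobutyryl-2,2-dimethylchroman-6-carbaldehyde F11. A Claisen–Schmidt condensation of F11 with commercial 5-methylhexan-2-one at its methyl group (Ba(OH)2, EtOH) would give the (E)-enone 11.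

## Further compounds

F1 | step 10 | 1-{5,7-dihydroxy-2,2-dimethyl-6-[6-methyl-1-(pyrrolidin-1-yl)heptyl]chroman-8-yl}-2-methylpropan-1-one (racemic) | CC(C)C(=O)c1c(O)c(C(CCCCC(C)C)N3CCCC3)c(O)c2c1OC(C)(C)CC2
F2 | step 9 | (R,E)-1-[5,7-bis(benzyloxy)-6-(3-hydroxy-6-methylhept-1-en-1-yl)-2,2-dimethylchroman-8-yl]-2-methylpropan-1-one | CC(C)C(=O)c1c(OCc3ccccc3)c(/C=C/[C@H](O)CCC(C)C)c(OCc3ccccc3)c2c1OC(C)(C)CC2
F3 | step 9 | (R,E)-1-[5,7-bis(benzyloxy)-8-isobutyryl-2,2-dimethylchroman-6-yl]-6-methylhept-1-en-3-yl methyl carbonate | CC(C)C(=O)c1c(OCc3ccccc3)c(/C=C/[C@H](OC(=O)OC)CCC(C)C)c(OCc3ccccc3)c2c1OC(C)(C)CC2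
F4 | step 2 | 2-methyl-1-(2,4,6-trihydroxyphenyl)propan-1-one | CC(C)C(=O)c1c(O)cc(O)cc1O
F5 | step 2 | 1-[4-(benzyloxy)-2,6-dihydroxyphenyl]-2-methylpropan-1-one | CC(C)C(=O)c1c(O)cc(OCc2ccccc2)cc1O
F6 | step 2 | 1-[5-(benzyloxy)-7-hydroxy-2,2-dimethyl-2H-chromen-8-yl]-2-methylpropan-1-one | CC(C)C(=O)c1c(O)cc(OCc3ccccc3)c2C=CC(C)(C)Oc12
F7 | step 8 | (R)-2-methyl-1-(2,4,6-trihydroxyphenyl)butan-1-one | CC[C@@H](C)C(=O)c1c(O)cc(O)cc1O
F8 | step 8 | (R)-1-[4-(benzyloxy)-2,6-dihydroxyphenyl]-2-methylbutan-1-one | CC[C@@H](C)C(=O)c1c(O)cc(OCc2ccccc2)cc1O
F9 | step 8 | (R)-1-[5-(benzyloxy)-7-hydroxy-2,2-dimethyl-2H-chromen-8-yl]-2-methylbutan-1-one | CC[C@@H](C)C(=O)c1c(O)cc(OCc3ccccc3)c2C=CC(C)(C)Oc12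
F10 | step 6 | 5,7-dihydroxy-8-isobutyryl-2,2-dimethylchroman-6-carbaldehyde | CC(C)C(=O)c1c(O)c(C=O)c(O)c2c1OC(C)(C)CC2
F11 | step 6 | 5,7-bis(benzyloxy)-8-isobutyryl-2,2-dimethylchroman-6-carbaldehyde | CC(C)C(=O)c1c(OCc3ccccc3)c(C=O)c(OCc3ccccc3)c2c1OC(C)(C)CC2
A1 | alternative 1 | 6-methylheptanal | CC(C)CCCCC=O
A2 | alternative 1 | ring B ortho-quinone methide, 8-isobutyryl-7-hydroxy-2,2-dimethyl-6-(6-methylheptylidene)-3,4-dihydro-2H-chromen-5(6H)-one | CC(C)CCCCC=C1C(=O)C2=C(OC(C)(C)CC2)C(C(=O)C(C)C)=C1O
A3 | alternative 1 | 1,1′-[(6-methylheptane-1,1-diyl)bis(5,7-dihydroxy-2,2-dimethylchroman-6,8-diyl)]bis(2-methylpropan-1-one) (ring B homodimer) | CC(C)CCCCC(c1c(O)c(C(=O)C(C)C)c2OC(C)(C)CCc2c1O)c1c(O)c(C(=O)C(C)C)c2OC(C)(C)CCc2c1O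
A4 | alternative 2 | 6,6′-(6-methylheptane-1,1-diyl)bis(2,2-dimethylchroman-5,7-diol) | CC(C)CCCCC(c1c(O)cc2OC(C)(C)CCc2c1O)c1c(O)cc2OC(C)(C)CCc2c1O
A5 | alternative 3 | (R)-1-{6-[1-(5,7-dihydroxy-8-isobutyryl-2,2-dimethylchroman-6-yl)-6-methylhept-1-en-1-yl]-5,7-dihydroxy-2,2-dimethylchroman-8-yl}-2-methylbutan-1-one (alkene geometry undefined) | CC[C@@H](C)C(=O)c1c(O)c(C(=CCCCC(C)C)c3c(O)c(C(=O)C(C)C)c4OC(C)(C)CCc4c3O)c(O)c2c1OC(C)(C)CC2
A6 | alternative 3 | (R)-1-[6-(5,7-dihydroxy-8-isobutyryl-2,2-dimethylchroman-6-carbonyl)-5,7-dihydroxy-2,2-dimethylchroman-8-yl]-2-methylbutan-1-one (diaryl ketone) | CC[C@@H](C)C(=O)c1c(O)c(C(=O)c3c(O)c(C(=O)C(C)C)c4OC(C)(C)CCc4c3O)c(O)c2c1OC(C)(C)CC2
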